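The route rests on disconnecting rings A and B of the labdane core at C5–C10 and C6–C7. An intramolecular Diels–Alder reaction of an E-alkenyl boronate (C5=C6), tethered through C4–C1 to a stereodefined tetrasubstituted diene (C10=C9–C8=C7), should close both rings in one operation and set C5, C6 and C10. It exploits the trans-fused A/B decalin with quaternary C10 and the trans arrangement of C4 and the C6 oxygen, which is carried as boron. The precursor is an acyclic triene whose boron bears threo-1,2-dicyclohexylethane-1,2-diol for facial control and whose C9 arm is a silyl-protected hydroxyethyl group; the 8,9-alkene that remains is the handle for the 9α-hydroxyl and 8α-methyl.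

Key step: step 9

Remark: atom numbers are labdane numbers (decalin C1–C10, side chain C11–C12, C17 on C8, C18 and C19 on C4, C20 on C10); α is the face opposite the C10 methyl group.
Remark: the diol enantiomer that favours the adduct of the target series (model under step 9) is assigned by a test reaction.

Step 1
Reactants: 1 but-3-yn-1-ol; 2 1-bromo-3-chloropropane
Product: 4 7-chlorohept-3-yn-1-ol, via dilithiated but-3-yn-1-ol 3 (not isolated)
Conditions: n-BuLi (2.1 equiv), THF/DMPU, −78 to 0 °C; then 2, −78 °C to rt
Reagents that add atoms: none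
Why: The acetylide carbon is the most nucleophilic site of the dianion and bromide leaves much faster than chloride, so this acetylide SN2 alkylation should give the chloroalkynol with the chloride kept for step 5.

Step 2
Reactants: 4 7-chlorohept-3-yn-1-ol
Product: 6 (3E)-7-chloro-3-iodo-4-methylhept-3-en-1-ol, via cyclic alkenylmagnesium alkoxide 5 (not isolated)
Conditions: Fe(acac)3 (20 mol%), MeMgBr (5 equiv), THF, −78 to 0 °C; then iodine (excess), −78 to 0 °C
Reagents that add atoms: methylmagnesium bromide, C[Mg]Br; iodine, [I][I]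
Why: This is an alkoxide-directed iron-catalysed syn-carbomagnesiation of a homopropargylic alcohol, which should place the methyl group on the distal alkyne carbon and magnesium on the proximal one in a five-membered chelate, so that iodinolysis with retention gives the tetrasubstituted iodoalkene with iodine cis to the new methyl group (the later diene geometry), the primary chloride being inert to MeMgBr at or below 0 °C.

Step 3
Reactants: 6 (3E)-7-chloro-3-iodo-4-methylhept-3-en-1-ol; 7 4,4,5,5-tetramethyl-2-(prop-1-en-2-yl)-1,3,2-dioxaborolane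
Product: 8 (3E)-7-chloro-4-methyl-3-(prop-1-en-2-yl)hept-3-en-1-ol
Conditions: Pd(OAc)2 (5 mol%), SPhos (10 mol%), K3PO4, THF/H2O, 60 °C
Reagents that add atoms: none
Why: Suzuki–Miyaura coupling of an alkenyl iodide proceeds with retention of alkene geometry, so the isopropenyl group should end up cis to the methyl group and trans to the chloropropyl chain, and neither the free hydroxyl nor the alkyl chloride should interfere.

Step 4
Reactants: 8 (3E)-7-chloro-4-methyl-3-(prop-1-en-2-yl)hept-3-en-1-ol
Product: 9 tert-butyl{[(3E)-7-chloro-4-methyl-3-(prop-1-en-2-yl)hept-3-en-1-yl]oxy}dimethylsilane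
Conditions: TBSCl, imidazole, CH2Cl2, rt
Reagents that add atoms: tert-butyldimethylsilyl chloride, CC(C)(C)[Si](C)(C)Cl
Why: Standard silylation of a primary alcohol, needed because a free hydroxyl would quench the carbanion of step 5 and the boranes of step 8.

Step 5
Reactants: 9 tert-butyl{[(3E)-7-chloro-4-methyl-3-(prop-1-en-2-yl)hept-3-en-1-yl]oxy}dimethylsilane; 10 isobutyronitrile
Product: 12 (6E)-7-[2-(tert-butyldimethylsilyloxy)ethyl]-2,2,6,8-tetramethylnona-6,8-dienenitrile, via lithiated isobutyronitrile 11 (not isolated)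
Conditions: 10, LiN(i-Pr)2 (LDA), THF, −78 °C; then 9, DMPU, NaI (10 mol%), −78 °C to rt
Reagents that add atoms: none
Why: SN2 alkylation of lithiated isobutyronitrile, a small and strongly nucleophilic tertiary carbanion, with the primary chloride under iodide catalysis should create the quaternary C4 with its two methyl groups, and the diene and silyl ether are inert to it.

Step 6
Reactants: 12 (6E)-7-[2-(tert-butyldimethylsilyloxy)ethyl]-2,2,6,8-tetramethylnona-6,8-dienenitrile
Product: 14 (6E)-7-[2-(tert-butyldimethylsilyloxy)ethyl]-2,2,6,8-tetramethylnona-6,8-dienal, via N-aluminated aldimine 13 (not isolated)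
Conditions: i-Bu2AlH (1.3 equiv), CH2Cl2, −78 °C; then aq. tartaric acid, 0 °C
Reagents that add atoms: water, O
Why: Partial reduction of a nitrile with i-Bu2AlH stops at the N-aluminated aldimine, which is hydrolysed on work-up to the aldehyde, and since the α-carbon is quaternary the aldehyde cannot enolise.

Step 7
Reactants: 14 (6E)-7-[2-(tert-butyldimethylsilyloxy)ethyl]-2,2,6,8-tetramethylnona-6,8-dienal
Product: 15 tert-butyl{[(3E)-4,8,8-trimethyl-3-(prop-1-en-2-yl)dec-3-en-9-yn-1-yl]oxy}dimethylsilane
Conditions: dimethyl (1-diazo-2-oxopropyl)phosphonate, K2CO3, MeOH, 0 °C to rt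
Reagents that add atoms: dimethyl (1-diazo-2-oxopropyl)phosphonate, CC(=O)C(=[N+]=[N-])P(=O)(OC)OC
Why: Seyferth–Gilbert homologation with the Ohira–Bestmann reagent converts non-enolisable aldehydes into terminal alkynes under mild base that should leave the silyl ether and the diene untouched.

Step 8
Reactants: 15 tert-butyl{[(3E)-4,8,8-trimethyl-3-(prop-1-en-2-yl)dec-3-en-9-yn-1-yl]oxy}dimethylsilane; 16 threo-1,2-dicyclohexylethane-1,2-diol, as the enantiomer that leads to the 10S series in step 9
Product: 18 trans-4,5-dicyclohexyl-2-[(1E,7E)-8-[2-(tert-butyldimethylsilyloxy)ethyl]-3,3,7,9-tetramethyldeca-1,7,9-trien-1-yl]-1,3,2-dioxaborolane, via catechol alkenylboronate 17 (not isolated)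
Conditions: catecholborane (1.2 equiv), Cy2BH (10 mol%), THF, rt; then 16 (1.3 equiv), rt
Reagents that add atoms: catecholborane, B1Oc2ccccc2O1
Why: Hydroboration of a terminal alkyne with catecholborane is a syn, anti-Markovnikov addition (run here with a dialkylborane catalyst at room temperature so that the diene is spared) that can only give the E-alkenyl boronate, and the labile catechol ester should then exchange with the aliphatic diol by transesterification to the robust chiral dioxaborolane.

Step 9
Reactants: 18 trans-4,5-dicyclohexyl-2-[(1E,7E)-8-[2-(tert-butyldimethylsilyloxy)ethyl]-3,3,7,9-tetramethyldeca-1,7,9-trien-1-yl]-1,3,2-dioxaborolane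
Product: 19 trans-4,5-dicyclohexyl-2-[12-(tert-butyldimethylsilyloxy)-13,14,15,16-tetranorlabd-8-en-6α-yl]-1,3,2-dioxaborolane (trans-fused, 5α-H, 10β-methyl)
Conditions: 1,2-dichlorobenzene (0.02 M), BHT (5 mol%), 175 °C, sealed vessel; then separation of the trans-fused diastereomers
Reagents that add atoms: none
Why: On heating, the E-alkenyl boronate (2π, C5=C6) should add suprafacially in a concerted [4+2] cycloaddition across the s-cis diene C7=C8–C9=C10 (4π), forming C6–C7 and C5–C10 and leaving the 8,9-alkene; the closest known reaction type is the thermal type 1 intramolecular Diels–Alder reaction of 1,7,9-decatrienes that carry an alkenyl boronate as dienophile. Ring B closes as the six-membered ring of the cycloaddition itself, and ring A closes in the same event as the fused six-membered ring spanned by the four-carbon tether C1–C4 between diene terminus C10 and dienophile carbon C5. C5 and C6 are fixed relative to each other by the E geometry of the dienophile (C4 and boron trans, hence 5α-H and 6α-boron), and C10 relative to C5 by the 7E diene geometry, which puts the methyl group inside and the tether outside, together with the anti (tether-exo, boron-endo) transition state that leads to the trans ring fusion with a 10β-methyl group. The step therefore needs anti over syn selectivity, which should be helped by the endo preference of the trigonal boron and by the quaternary C4, which in the syn arrangement would have to sit under the substituted C9, and it needs one diene face, which is the task of the diol: the ring carbon on the oxygen syn to C5 lies below C8 and C17 in the boron-endo arrangement and should turn its cyclohexyl group away from the diene. As this facial bias may be only moderate, the two trans-fused adducts, which are diastereomers through the diol, are to be separated here by chromatography or crystallisation so that only 19 goes on. High dilution and a radical inhibitor are used because the inside methyl group slows the cycloaddition and makes a 1,5-hydrogen shift of the diene a possible side reaction.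

Step 10
Reactants: 19 trans-4,5-dicyclohexyl-2-[12-(tert-butyldimethylsilyloxy)-13,14,15,16-tetranorlabd-8-en-6α-yl]-1,3,2-dioxaborolane
Product: 20 12-(tert-butyldimethylsilyloxy)-13,14,15,16-tetranorlabd-8-en-6α-ol
Conditions: H2O2 (30% aq.), NaOH, THF, 0 °C to rt
Reagents that add atoms: hydrogen peroxide, OO
Why: Oxidation of a C–B bond with alkaline hydrogen peroxide proceeds by 1,2-migration of carbon from boron to oxygen with retention, so the 6α-boronate should give the 6α-alcohol, and the tetrasubstituted alkene is inert to this nucleophilic oxidant.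

Step 11
Reactants: 20 12-(tert-butyldimethylsilyloxy)-13,14,15,16-tetranorlabd-8-en-6α-ol
Product: 21 8α,9α-epoxy-12-(tert-butyldimethylsilyloxy)-13,14,15,16-tetranorlabdan-6α-ol
Conditions: mCPBA, NaHCO3, CH2Cl2, 0 °C
Reagents that add atoms: 3-chloroperoxybenzoic acid, OOC(=O)c1cccc(Cl)c1
Why: Prilezhaev epoxidation of the electron-rich tetrasubstituted 8,9-alkene should take place on the α face, because the β face is shielded by the axial C10 methyl group and hydrogen bonding of the peracid to the α-hydroxyl at C6 can only reinforce this, which sets C8 and C9 as the 8α,9α-epoxide.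

Step 12
Reactants: 21 8α,9α-epoxy-12-(tert-butyldimethylsilyloxy)-13,14,15,16-tetranorlabdan-6α-ol
Product: 22 12-(tert-butyldimethylsilyloxy)-13,14,15,16-tetranorlabd-8(17)-ene-6α,9α-diol
Conditions: Et2AlTMP (4 equiv, from LiTMP and Et2AlCl), toluene, 0 °C to rt
Reagents that add atoms: none
Why: Isomerisation of an epoxide to an allylic alcohol by an aluminium amide is a syn β-elimination in which aluminium holds the epoxide oxygen and the amide removes the most accessible β-hydrogen, here one of the C17 methyl hydrogens, so the C8–O bond should open and the oxygen stay on C9 as the 9α-hydroxyl, while abstraction at C7 would give the 7-ene, which converges in step 13.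

Step 13
Reactants: 22 12-(tert-butyldimethylsilyloxy)-13,14,15,16-tetranorlabd-8(17)-ene-6α,9α-diol
Product: 23 12-(tert-butyldimethylsilyloxy)-13,14,15,16-tetranorlabdane-6α,9α-diol with C17 α (8β-H)
Conditions: Mn(dpm)3 (10 mol%), PhSiH3, TBHP, i-PrOH, rt
Reagents that add atoms: none
Why: Metal-hydride hydrogen-atom-transfer hydrogenation generates the tertiary C8 radical and reduces it under thermodynamic control, so C17 should become the equatorial 8α-methyl group, which avoids the 1,3-diaxial clash with the C10 methyl group that the opposite epimer would suffer.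

Step 14
Reactants: 23 12-(tert-butyldimethylsilyloxy)-13,14,15,16-tetranorlabdane-6α,9α-diol
Product: 24 6α-acetoxy-12-(tert-butyldimethylsilyloxy)-13,14,15,16-tetranorlabdan-9α-ol
Conditions: Ac2O, pyridine, DMAP (cat.), CH2Cl2, rt
Reagents that add atoms: acetic anhydride, CC(=O)OC(C)=O
Why: Acylation with acetic anhydride and DMAP distinguishes the secondary equatorial 6α-hydroxyl from the hindered tertiary 9α-hydroxyl, which should stay free.

Step 15
Reactants: 24 6α-acetoxy-12-(tert-butyldimethylsilyloxy)-13,14,15,16-tetranorlabdan-9α-ol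
Product: 25 6α-acetoxy-13,14,15,16-tetranorlabdane-9α,12-diol
Conditions: HF·pyridine, THF/pyridine, 0 °C to rt
Reagents that add atoms: none
Why: Fluoride-mediated cleavage of the Si–O bond under buffered, weakly acidic conditions should free the primary alcohol without hydrolysis or migration of the acetate.

Step 16
Reactants: 25 6α-acetoxy-13,14,15,16-tetranorlabdane-9α,12-diol
Product: 26 6α-acetoxy-12-iodo-13,14,15,16-tetranorlabdan-9α-ol
Conditions: PPh3, iodine, imidazole, CH2Cl2, 0 °C to rt
Reagents that add atoms: iodine, [I][I]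
Why: Appel-type iodination converts only the primary alcohol into the iodide by SN2 displacement of the alkoxyphosphonium ion, a path that is closed to the tertiary hydroxyl.

Step 17
Reactants: 26 6α-acetoxy-12-iodo-13,14,15,16-tetranorlabdan-9α-ol; 27 3-bromofuran-2(5H)-one
Product: 28 6α-acetoxy-9α-hydroxylabd-13-en-16,15-olide (target)
Conditions: NiBr2(dme) (10 mol%), 4,4'-di-tert-butyl-2,2'-bipyridine (10 mol%), Mn powder (3 equiv), NaI (0.5 equiv), DMA, 25 °C; 27 (2 equiv)
Reagents that add atoms: none
Why: Nickel-catalysed reductive cross-electrophile coupling joins a primary alkyl iodide and an alkenyl bromide at the two halogen-bearing carbons (C12 and C13), the bromide adding oxidatively to nickel and the alkyl radical from the iodide being captured there, and its neutral conditions should tolerate the free tertiary alcohol, the acetate and the lactone.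

Compound list
1 | but-3-yn-1-ol | C#CCCO | starting material
2 | 1-bromo-3-chloropropane | ClCCCBr | starting material
3 | dilithiated but-3-yn-1-ol (lithium 4-lithiobut-3-yn-1-olate) | [Li]C#CCCO[Li] | intermediate
4 | 7-chlorohept-3-yn-1-ol | ClCCCC#CCCO | intermediate
5 | (3E)-3-(5-chloropentan-2-ylidene)-1,2-oxamagnesolane (magnesium cis to the new methyl group, chelated by the alkoxide) | ClCCC/C(C)=C1\CCO[Mg]1 | intermediate
6 | (3E)-7-chloro-3-iodo-4-methylhept-3-en-1-ol (iodine cis to methyl) | ClCCC/C(C)=C(/I)CCO | intermediate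
7 | 4,4,5,5-tetramethyl-2-(prop-1-en-2-yl)-1,3,2-dioxaborolane | CC(=C)B1OC(C)(C)C(C)(C)O1 | starting material
8 | (3E)-7-chloro-4-methyl-3-(prop-1-en-2-yl)hept-3-en-1-ol (isopropenyl cis to methyl) | ClCCC/C(C)=C(/C(C)=C)CCO | intermediate
9 | tert-butyl{[(3E)-7-chloro-4-methyl-3-(prop-1-en-2-yl)hept-3-en-1-yl]oxy}dimethylsilane | ClCCC/C(C)=C(/C(C)=C)CCO[Si](C)(C)C(C)(C)C | intermediate
10 | isobutyronitrile | CC(C)C#N | starting material
11 | lithiated isobutyronitrile (2-lithio-2-methylpropanenitrile) | [Li]C(C)(C)C#N | intermediate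
12 | (6E)-7-[2-(tert-butyldimethylsilyloxy)ethyl]-2,2,6,8-tetramethylnona-6,8-dienenitrile | N#CC(C)(C)CCC/C(C)=C(/C(C)=C)CCO[Si](C)(C)C(C)(C)C | intermediate
13 | (6E)-N-(diisobutylalumanyl)-7-[2-(tert-butyldimethylsilyloxy)ethyl]-2,2,6,8-tetramethylnona-6,8-dien-1-imine | CC(C)C[Al](CC(C)C)N=CC(C)(C)CCC/C(C)=C(/C(C)=C)CCO[Si](C)(C)C(C)(C)C | intermediate
14 | (6E)-7-[2-(tert-butyldimethylsilyloxy)ethyl]-2,2,6,8-tetramethylnona-6,8-dienal | O=CC(C)(C)CCC/C(C)=C(/C(C)=C)CCO[Si](C)(C)C(C)(C)C | intermediate
15 | tert-butyl{[(3E)-4,8,8-trimethyl-3-(prop-1-en-2-yl)dec-3-en-9-yn-1-yl]oxy}dimethylsilane | C#CC(C)(C)CCC/C(C)=C(/C(C)=C)CCO[Si](C)(C)C(C)(C)C | intermediate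
16 | threo-1,2-dicyclohexylethane-1,2-diol (one enantiomer; the SMILES of 16, 18 and 19 omit the configuration of the diol) | OC(C1CCCCC1)C(O)C1CCCCC1 | starting material
17 | 2-[(1E,7E)-8-[2-(tert-butyldimethylsilyloxy)ethyl]-3,3,7,9-tetramethyldeca-1,7,9-trien-1-yl]-1,3,2-benzodioxaborole | B1(Oc2ccccc2O1)/C=C/C(C)(C)CCC/C(C)=C(/C(C)=C)CCO[Si](C)(C)C(C)(C)C | intermediate
18 | trans-4,5-dicyclohexyl-2-[(1E,7E)-8-[2-(tert-butyldimethylsilyloxy)ethyl]-3,3,7,9-tetramethyldeca-1,7,9-trien-1-yl]-1,3,2-dioxaborolane | B1(OC(C2CCCCC2)C(O1)C3CCCCC3)/C=C/C(C)(C)CCC/C(C)=C(/C(C)=C)CCO[Si](C)(C)C(C)(C)C | intermediate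
19 | trans-4,5-dicyclohexyl-2-[12-(tert-butyldimethylsilyloxy)-13,14,15,16-tetranorlabd-8-en-6α-yl]-1,3,2-dioxaborolane (trans-decalin, 5α-H, 6α-B, 10β-CH3) | B1(OC(C2CCCCC2)C(O1)C3CCCCC3)[C@H]4CC(C)=C(CCO[Si](C)(C)C(C)(C)C)[C@@]5(C)CCCC(C)(C)[C@H]45 | intermediate
20 | 12-(tert-butyldimethylsilyloxy)-13,14,15,16-tetranorlabd-8-en-6α-ol; (1S,4aS,8aS)-4-[2-(tert-butyldimethylsilyloxy)ethyl]-3,4a,8,8-tetramethyl-1,2,4a,5,6,7,8,8a-octahydronaphthalen-1-ol | O[C@H]1CC(C)=C(CCO[Si](C)(C)C(C)(C)C)[C@@]2(C)CCCC(C)(C)[C@H]12 | intermediate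
21 | 8α,9α-epoxy-12-(tert-butyldimethylsilyloxy)-13,14,15,16-tetranorlabdan-6α-ol | O[C@H]1C[C@@]2(C)O[C@@]2(CCO[Si](C)(C)C(C)(C)C)[C@@]3(C)CCCC(C)(C)[C@H]13 | intermediate
22 | 12-(tert-butyldimethylsilyloxy)-13,14,15,16-tetranorlabd-8(17)-ene-6α,9α-diol; (1S,4R,4aS,8aS)-4-[2-(tert-butyldimethylsilyloxy)ethyl]-4a,8,8-trimethyl-3-methylidenedecahydronaphthalene-1,4-diol | O[C@H]1CC(=C)[C@](O)(CCO[Si](C)(C)C(C)(C)C)[C@@]2(C)CCCC(C)(C)[C@H]12 | intermediate
23 | 12-(tert-butyldimethylsilyloxy)-13,14,15,16-tetranorlabdane-6α,9α-diol with C17 α; (1S,3R,4R,4aS,8aS)-4-[2-(tert-butyldimethylsilyloxy)ethyl]-3,4a,8,8-tetramethyldecahydronaphthalene-1,4-diol | O[C@H]1C[C@@H](C)[C@](O)(CCO[Si](C)(C)C(C)(C)C)[C@@]2(C)CCCC(C)(C)[C@H]12 | intermediate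
24 | 6α-acetoxy-12-(tert-butyldimethylsilyloxy)-13,14,15,16-tetranorlabdan-9α-ol | CC(=O)O[C@H]1C[C@@H](C)[C@](O)(CCO[Si](C)(C)C(C)(C)C)[C@@]2(C)CCCC(C)(C)[C@H]12 | intermediate
25 | 6α-acetoxy-13,14,15,16-tetranorlabdane-9α,12-diol | CC(=O)O[C@H]1C[C@@H](C)[C@](O)(CCO)[C@@]2(C)CCCC(C)(C)[C@H]12 | intermediate
26 | 6α-acetoxy-12-iodo-13,14,15,16-tetranorlabdan-9α-ol | CC(=O)O[C@H]1C[C@@H](C)[C@](O)(CCI)[C@@]2(C)CCCC(C)(C)[C@H]12 | intermediate
27 | 3-bromofuran-2(5H)-one | O=C1OCC=C1Br | starting material
28 | 6α-acetoxy-9α-hydroxylabd-13-en-16,15-olide; [(1S,3R,4R,4aS,8aS)-4-hydroxy-3,4a,8,8-tetramethyl-4-[2-(2-oxo-2,5-dihydrofuran-3-yl)ethyl]decahydronaphthalen-1-yl] acetate | CC(=O)O[C@H]1C[C@@H](C)[C@](O)(CCC2=CCOC2=O)[C@@]2(C)CCCC(C)(C)[C@H]12 | target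

Total step count: 17. Longest linear sequence: 17 steps (1 and 2 to 28); 7, 10, 16 and 27 enter as purchased compounds.

Steps most likely to fail

Step 9. The cycloaddition may be too slow at temperatures the diene tolerates, so that the 1,5-hydrogen shift from the inside methyl group to C7 takes over. The boron-endo preference may be too weak to hold the anti transition state, which would give cis-fused material. The diol may also impart little facial bias, and the two trans-fused diastereomers may not separate. The fallback sets out from 15 and returns at 20. Hydroboration of 15 with dicyclohexylborane (1.0 equiv, THF, 0 °C) should give dicyclohexyl[(1E,7E)-8-[2-(tert-butyldimethylsilyloxy)ethyl]-3,3,7,9-tetramethyldeca-1,7,9-trien-1-yl]borane F1. As a dialkyl(alkenyl)borane this is a far stronger dienophile than a boronate and has a more pronounced endo preference for boron, so warming (THF or toluene, 60–80 °C) is expected to give the racemic cycloadduct dicyclohexyl[12-(tert-butyldimethylsilyloxy)-13,14,15,16-tetranorlabd-8-en-6α-yl]borane F2 in the same flask. Oxidation with NaOH/H2O2 should then give racemic 12-(tert-butyldimethylsilyloxy)-13,14,15,16-tetranorlabd-8-en-6α-ol F3. Absolute configuration is then secured by classical resolution: esterification with (1S)-camphanic chloride (pyridine, DMAP), separation of the diastereomeric esters to obtain the (1S,4R)-camphanate of 20 F4, and hydrolysis (LiOH, THF/MeOH/H2O) to release 20.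

Step 17. The alkyl radical may add in a conjugate fashion to C4 of the bromobutenolide instead of being captured at nickel, or the butenolide may be lost by reductive debromination or homocoupling. The fallback sets out from 26 and returns at 28. 3-(Phenylsulfanyl)dihydrofuran-2(3H)-one F5 is made from 2-bromo-4-butanolide and thiophenol (Et3N, CH2Cl2). Its lithium enolate (LiN(SiMe3)2, THF/HMPA, −78 to 0 °C, used in excess to cover the tertiary hydroxyl) is alkylated with 26 to give 6α-acetoxy-9α-hydroxy-13-(phenylsulfanyl)labdan-16,15-olide F6 as a mixture of C13 epimers. Oxidation with mCPBA (CH2Cl2, −78 °C) gives the sulfoxide 6α-acetoxy-9α-hydroxy-13-(phenylsulfinyl)labdan-16,15-olide F7, which is not isolated. Heating it in toluene at 100 °C should bring about syn-elimination of benzenesulfenic acid toward the ring methylene and give 28.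

Step 12. Proton abstraction may occur at C11 instead of C17 or C7, which would open the C9–O bond and leave the hydroxyl at C8, or the hindered tetrasubstituted epoxide may resist the base. The fallback sets out from 21 and returns at 23, so it also replaces step 13. Dissolving-metal reduction of 21 (lithium, ethylamine, t-BuOH, −78 to 0 °C) is expected, by the trans-diaxial opening rule for reductive cleavage of rigid epoxides, to break the C8–O bond, keep the axial 9α-hydroxyl and protonate C8 so that C17 is equatorial. No new compound is made on the way.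

Further compounds
F1 | step 9 | dicyclohexyl[(1E,7E)-8-[2-(tert-butyldimethylsilyloxy)ethyl]-3,3,7,9-tetramethyldeca-1,7,9-trien-1-yl]borane | B(C1CCCCC1)(C2CCCCC2)/C=C/C(C)(C)CCC/C(C)=C(/C(C)=C)CCO[Si](C)(C)C(C)(C)C
F2 | step 9 | racemic dicyclohexyl[12-(tert-butyldimethylsilyloxy)-13,14,15,16-tetranorlabd-8-en-6α-yl]borane (both enantiomers) | B(C1CCCCC1)(C2CCCCC2)[C@H]3CC(C)=C(CCO[Si](C)(C)C(C)(C)C)[C@@]4(C)CCCC(C)(C)[C@H]34.B(C1CCCCC1)(C2CCCCC2)[C@@H]3CC(C)=C(CCO[Si](C)(C)C(C)(C)C)[C@]4(C)CCCC(C)(C)[C@@H]34
F3 | step 9 | racemic 12-(tert-butyldimethylsilyloxy)-13,14,15,16-tetranorlabd-8-en-6α-ol (20 and its enantiomer) | O[C@H]1CC(C)=C(CCO[Si](C)(C)C(C)(C)C)[C@@]2(C)CCCC(C)(C)[C@H]12.O[C@@H]1CC(C)=C(CCO[Si](C)(C)C(C)(C)C)[C@]2(C)CCCC(C)(C)[C@@H]12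
F4 | step 9 | (1S,4R)-camphanate of 20 | O=C(O[C@H]1CC(C)=C(CCO[Si](C)(C)C(C)(C)C)[C@@]2(C)CCCC(C)(C)[C@H]12)[C@@]34CC[C@@](C)(C(=O)O3)C4(C)C
F5 | step 17 | 3-(phenylsulfanyl)dihydrofuran-2(3H)-one | O=C1OCCC1Sc1ccccc1
F6 | step 17 | 6α-acetoxy-9α-hydroxy-13-(phenylsulfanyl)labdan-16,15-olide (C13 epimers) | CC(=O)O[C@H]1C[C@@H](C)[C@](O)(CCC2(Sc3ccccc3)CCOC2=O)[C@@]2(C)CCCC(C)(C)[C@H]12
F7 | step 17 | 6α-acetoxy-9α-hydroxy-13-(phenylsulfinyl)labdan-16,15-olide (C13 and sulfur epimers) | CC(=O)O[C@H]1C[C@@H](C)[C@](O)(CCC2(S(=O)c3ccccc3)CCOC2=O)[C@@]2(C)CCCC(C)(C)[C@H]12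
F0 | step 12 | none | none
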